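The route rests on cutting the C2–C3 bond of the quinone ring (C1, C2, C3, C4, C4a, C8a). C1=O, C2–OH and C4=O together are the enol form of a naphthalene-1,2,4-trione. C2–C3 is therefore an enolate–ester bond at unchanged oxidation level. One Dieckmann closure forms C2–C3, builds the second ring and delivers the hydroxyquinone without an oxidant. Its precursor is a pentasubstituted benzene. It carries a methyl α-keto ester (C1, C2) ortho to an (S)-4-silyloxypentanoyl ketone (C4, C3 and the side chain), with all three methoxy groups already placed. The stereocentre is taken intact from (S)-γ-valerolactone.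

Key step: step 7

Locants: the quinone numbering of the target is used throughout. C1 is the carbonyl at C8a, C2 is C–OH, C3 is the side-chain carbon, and C4 is the carbonyl at C4a. OMe sits at C5, C6 and C8, and H at C7.

Remark on the arene: in a 1,2,4-trimethoxybenzene, electrophiles go to the later C8a. Bases are expected to go to the later C7, between two methoxy groups, and this holds for the 5-bromo derivative too. The C4a–C4 bond is therefore made from a bromide whose position is fixed by the starting material. The bromine for C8a is added afterwards by electrophilic substitution.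

Assumption: enol acetal 11 is treated as an E/Z mixture, because both isomers give the same ketone. Compounds 6, 16 and F1 are epimer mixtures at centres that later disappear.

Step 1
Reactants: 1 5-bromovanillin
Product: 3 1-bromo-2,3,5-trimethoxybenzene, via hydroquinone 2 (not isolated)
Conditions: 30% H2O2, aq NaOH, N2, 0 °C to rt; then Me2SO4, NaOH, trace Na2S2O4, rt to 40 °C
Reagents that add atoms: hydrogen peroxide, OO; dimethyl sulfate, COS(=O)(=O)OC
Why: Dakin oxidation of a p-hydroxybenzaldehyde replaces CHO by OH exactly at the carbon that becomes C8, and Williamson methylation of both phenoxides in the same basic medium avoids handling the air-sensitive hydroquinone 2.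

Step 2
Reactants: 3 1-bromo-2,3,5-trimethoxybenzene; 4 (S)-γ-valerolactone
Product: 7 (S)-4-hydroxy-1-(2,3,5-trimethoxyphenyl)pentan-1-one, via aryllithium 5 (not isolated), via lithium lactolate 6 (not isolated)
Conditions: n-BuLi, THF, −78 °C; cannulated into 4 (1.2 equiv), THF, −78 °C; AcOH, −78 °C
Reagents that add atoms: none
Why: Bromine–lithium exchange followed by 1,2-addition of the aryllithium to a γ-lactone fixes the metal at the later C4a with no amine or ortho-halogen present, inverse addition at −78 °C lets the adduct rest as lactolate 6 so that a second addition is avoided, and the stereocentre of 4 is a spectator whose C–O bond is never broken.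

Step 3
Reactants: 7 (S)-4-hydroxy-1-(2,3,5-trimethoxyphenyl)pentan-1-one
Product: 8 (S)-4-(tert-butyldimethylsilyloxy)-1-(2,3,5-trimethoxyphenyl)pentan-1-one
Conditions: TBSCl, imidazole, DMF, rt
Reagents that add atoms: tert-butyldimethylsilyl chloride, CC(C)(C)[Si](C)(C)Cl
Why: Imidazole-promoted silylation of the secondary alcohol drains any cyclic lactol tautomer through the open hydroxy ketone, because a tertiary lactol hydroxyl is silylated far more slowly, and it leaves the C–O bond of the stereocentre intact.

Step 4
Reactants: 8 (S)-4-(tert-butyldimethylsilyloxy)-1-(2,3,5-trimethoxyphenyl)pentan-1-one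
Product: 9 (S)-1-(2-bromo-3,5,6-trimethoxyphenyl)-4-(tert-butyldimethylsilyloxy)pentan-1-one
Conditions: NBS (1.0 equiv), MeCN, 0 °C
Reagents that add atoms: N-bromosuccinimide, O=C1CCC(=O)N1Br
Why: In this electrophilic aromatic bromination C6′ (the later C8a) is para to the 3′-methoxy and ortho to the 5′-methoxy group whereas C4′ is buried between two methoxy groups, so bromine enters next to the carbonyl substituent as it does in 3,5-dimethoxyaryl ketones and esters, and the neutral medium spares the silyl ether and the α-CH2.

Step 5
Reactants: 9 (S)-1-(2-bromo-3,5,6-trimethoxyphenyl)-4-(tert-butyldimethylsilyloxy)pentan-1-one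
Product: 11 1-bromo-2-[(4S)-4-(tert-butyldimethylsilyloxy)-1-(methoxymethoxy)pent-1-en-1-yl]-3,4,6-trimethoxybenzene, via potassium enolate 10 (not isolated)
Conditions: KHMDS, THF–DMPU, −78 °C; MOMCl, −78 to 0 °C
Reagents that add atoms: chloromethyl methyl ether, COCCl
Why: O-Alkylation of the dissociated potassium enolate 10 with a hard chloromethyl ether masks the ketone by a reaction remote from the carbonyl carbon, which Br and OMe shield too well for ordinary acetalisation, it gives a mask that (unlike a silyl enol ether) cannot migrate to a neighbouring carbanion, and no aryne can form because no hydrogen stands ortho to bromine.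

Step 6
Reactants: 11 1-bromo-2-[(4S)-4-(tert-butyldimethylsilyloxy)-1-(methoxymethoxy)pent-1-en-1-yl]-3,4,6-trimethoxybenzene; 12 dimethyl oxalate
Product: 15 methyl 2-oxo-2-{3,4,6-trimethoxy-2-[(S)-4-(tert-butyldimethylsilyloxy)pentanoyl]phenyl}acetate, via aryllithium 13 (not isolated), via enol acetal keto ester 14 (not isolated)
Conditions: n-BuLi, THF, −78 °C; cannulated into 12 (3 equiv), THF, −78 °C; then 0.5 M aq HCl, THF, 0 °C
Reagents that add atoms: water, O
Why: This is bromine–lithium exchange and acylation of the aryllithium with an oxalate diester (the standard α-keto ester synthesis), in which exchange at −78 °C outruns any attack on enol acetal or silyl ether, inverse addition of hindered 13 to excess 12 stops after one addition, and dilute acid then hydrolyses only the enol acetal of 14 by protonation at C3, well before the secondary TBS ether or the methyl ester respond.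

Step 7
Reactants: 15 methyl 2-oxo-2-{3,4,6-trimethoxy-2-[(S)-4-(tert-butyldimethylsilyloxy)pentanoyl]phenyl}acetate
Product: 18 2-hydroxy-5,6,8-trimethoxy-3-[(S)-2-(tert-butyldimethylsilyloxy)propyl]-1,4-naphthoquinone, via trione 16 (not isolated), via sodium quinonate 17 (not isolated)
Conditions: NaOMe (2.5 equiv), dry MeOH–THF, Ar, 0 to 40 °C; then 1 M aq HCl to pH 3, 0 °C
Reagents that add atoms: none
Why: Methoxide reversibly deprotonates C3, the only α-carbon of the C4 ketone, and the enolate carbon adds to the ester carbonyl C2; loss of methoxide gives trione 16, which is deprotonated at once to the delocalised anion 17 and set free as 18 on acidification. The reaction type is the Dieckmann (intramolecular Claisen) condensation of a ketone enolate with an ester, the same acyl transfer that operates in alkoxide-induced rearrangements of enol lactones to cyclic 1,3-diketones and hydroxynaphthoquinones. The ring C1–C2–C3–C4–C4a–C8a closes in the 6-(enolendo)-exo-trig mode. No stereocentre is formed because C3 ends up sp2, and the silyloxy-bearing carbon has no acidic hydrogen and sits one carbon too far from C3 for β-elimination, so its S configuration is kept. The selectivity needed is ester C2 over the more electrophilic ketone C1: addition to C1 gives a five-membered aldolate with a quaternary carbon pressed against the C8 methoxy group, this adduct reverts under the equilibrating conditions and C1 is partly parked as its methanol hemiketal, whereas the six-membered closure ends in the anion of a vinylogous carboxylic acid and is not reversed. Methoxide matched to the methyl ester and to the aryl methyl ethers makes every exchange degenerate, and dry conditions prevent saponification to an unreactive keto carboxylate.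

Step 8
Reactants: 18 2-hydroxy-5,6,8-trimethoxy-3-[(S)-2-(tert-butyldimethylsilyloxy)propyl]-1,4-naphthoquinone
Product: 19 2-hydroxy-3-[(S)-2-hydroxypropyl]-5,6,8-trimethoxy-1,4-naphthoquinone
Conditions: TBAF (3 equiv), THF, 0 °C to rt; 1 M aq HCl to pH 3
Reagents that add atoms: none
Why: In this fluoride-induced Si–O cleavage the basic medium holds the C2 hydroxyl as its unreactive anion, which prevents acid-catalysed addition–elimination of the liberated alcohol at C2 (dihydrofuran formation), and the C–O bond at the stereocentre is not involved so the S configuration is retained.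

Step 9
Reactants: 19 2-hydroxy-3-[(S)-2-hydroxypropyl]-5,6,8-trimethoxy-1,4-naphthoquinone
Product: 21 3-[(S)-2-acetoxypropyl]-2-hydroxy-5,6,8-trimethoxy-1,4-naphthoquinone (CNP0321270.1), via diacetate 20 (not isolated)
Conditions: Ac2O, pyridine, DMAP (cat.), CH2Cl2, 0 °C to rt; then MeOH, rt
Reagents that add atoms: acetic anhydride, CC(=O)OC(C)=O
Why: DMAP-catalysed acetylation esterifies both hydroxyls with retention at the stereocentre to give 20, and chemoselective methanolysis in the same flask then cleaves only its C2 enol acetate, a vinylogous mixed anhydride with the stabilised quinonate as leaving group, while the secondary alkyl acetate is inert.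

Compound list
1 | 5-bromovanillin (3-bromo-4-hydroxy-5-methoxybenzaldehyde) | COc1cc(C=O)cc(Br)c1O | starting material
2 | 2-bromo-6-methoxybenzene-1,4-diol | COc1cc(O)cc(Br)c1O | intermediate
3 | 1-bromo-2,3,5-trimethoxybenzene | COc1cc(Br)c(OC)c(OC)c1 | intermediate
4 | (S)-γ-valerolactone [(5S)-5-methyloxolan-2-one] | C[C@H]1CCC(=O)O1 | starting material
5 | (2,3,5-trimethoxyphenyl)lithium | [Li]c1cc(OC)cc(OC)c1OC | intermediate
6 | lithium (5S)-5-methyl-2-(2,3,5-trimethoxyphenyl)oxolan-2-olate (C2 epimers) | [Li+].[O-]C1(CC[C@H](C)O1)c2cc(OC)cc(OC)c2OC | intermediate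
7 | (S)-4-hydroxy-1-(2,3,5-trimethoxyphenyl)pentan-1-one | COc1cc(OC)c(OC)c(C(=O)CC[C@H](C)O)c1 | intermediate
8 | (S)-4-(tert-butyldimethylsilyloxy)-1-(2,3,5-trimethoxyphenyl)pentan-1-one | COc1cc(OC)c(OC)c(C(=O)CC[C@H](C)O[Si](C)(C)C(C)(C)C)c1 | intermediate
9 | (S)-1-(2-bromo-3,5,6-trimethoxyphenyl)-4-(tert-butyldimethylsilyloxy)pentan-1-one | COc1cc(OC)c(Br)c(C(=O)CC[C@H](C)O[Si](C)(C)C(C)(C)C)c1OC | intermediate
10 | potassium enolate of 9 | [K+].[O-]C(=CC[C@H](C)O[Si](C)(C)C(C)(C)C)c1c(Br)c(OC)cc(OC)c1OC | intermediate
11 | 1-bromo-2-[(4S)-4-(tert-butyldimethylsilyloxy)-1-(methoxymethoxy)pent-1-en-1-yl]-3,4,6-trimethoxybenzene (E/Z) | COCOC(=CC[C@H](C)O[Si](C)(C)C(C)(C)C)c1c(Br)c(OC)cc(OC)c1OC | intermediate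
12 | dimethyl oxalate | COC(=O)C(=O)OC | starting material
13 | {2-[(4S)-4-(tert-butyldimethylsilyloxy)-1-(methoxymethoxy)pent-1-en-1-yl]-3,4,6-trimethoxyphenyl}lithium | [Li]c1c(OC)cc(OC)c(OC)c1C(OCOC)=CC[C@H](C)O[Si](C)(C)C(C)(C)C | intermediate
14 | methyl 2-{2-[(4S)-4-(tert-butyldimethylsilyloxy)-1-(methoxymethoxy)pent-1-en-1-yl]-3,4,6-trimethoxyphenyl}-2-oxoacetate | COC(=O)C(=O)c1c(OC)cc(OC)c(OC)c1C(OCOC)=CC[C@H](C)O[Si](C)(C)C(C)(C)C | intermediate
15 | methyl 2-oxo-2-{3,4,6-trimethoxy-2-[(S)-4-(tert-butyldimethylsilyloxy)pentanoyl]phenyl}acetate | COC(=O)C(=O)c1c(OC)cc(OC)c(OC)c1C(=O)CC[C@H](C)O[Si](C)(C)C(C)(C)C | intermediate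
16 | 5,6,8-trimethoxy-3-[(S)-2-(tert-butyldimethylsilyloxy)propyl]naphthalene-1,2,4(3H)-trione (C3 epimers) | COc1cc(OC)c2c(c1OC)C(=O)C(C[C@H](C)O[Si](C)(C)C(C)(C)C)C(=O)C2=O | intermediate
17 | sodium salt of 18 (C2 oxido quinone) | [Na+].COc1cc(OC)c2c(c1OC)C(=O)C(C[C@H](C)O[Si](C)(C)C(C)(C)C)=C([O-])C2=O | intermediate
18 | 2-hydroxy-5,6,8-trimethoxy-3-[(S)-2-(tert-butyldimethylsilyloxy)propyl]-1,4-naphthoquinone | COc1cc(OC)c2c(c1OC)C(=O)C(C[C@H](C)O[Si](C)(C)C(C)(C)C)=C(O)C2=O | intermediate
19 | 2-hydroxy-3-[(S)-2-hydroxypropyl]-5,6,8-trimethoxy-1,4-naphthoquinone | COc1cc(OC)c2c(c1OC)C(=O)C(C[C@H](C)O)=C(O)C2=O | intermediate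
20 | 2-acetoxy-3-[(S)-2-acetoxypropyl]-5,6,8-trimethoxy-1,4-naphthoquinone | COc1cc(OC)c2c(c1OC)C(=O)C(C[C@H](C)OC(C)=O)=C(OC(C)=O)C2=O | intermediate
21 | 3-[(S)-2-acetoxypropyl]-2-hydroxy-5,6,8-trimethoxy-1,4-naphthoquinone (CNP0321270.1) | COc1cc(OC)c2c(c1OC)C(=O)C(C[C@H](C)OC(C)=O)=C(O)C2=O | target

Total step count: 9. Longest linear sequence: 9 steps (1 to 21; lactone 4 enters at step 2 and oxalate 12 at step 6).

Steps most likely to fail

Step 7. The C3 enolate may be consumed at the C1 ketone, with the aldol adduct losing water instead of reverting. Adventitious hydroxide may also saponify the keto ester and stop the acyl transfer. The fallback uses a different ring-closing bond and leaves the route at 9. A crossed Claisen condensation of its lithium enolate with 12 (LiHMDS, THF, −78 to 0 °C) makes C2–C3 intermolecularly. It gives methyl (5S)-3-(2-bromo-3,5,6-trimethoxybenzoyl)-5-(tert-butyldimethylsilyloxy)-2-oxohexanoate F1. F1 is treated with LiHMDS and then with n-BuLi at −100 °C. Deprotonation ties up both ketone carbonyls, so bromine–lithium exchange is followed by closure of C8a–C1 on the only free electrophile, the ester (Parham cyclisation). Acidic work-up comes back to the route at 18, and steps 5 to 7 are bypassed.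

Step 6. The crowded aryllithium may be protonated before it is acylated, may add twice to the oxalate, or the silyl ether may be lost in the acid stage. The fallback needs no carbanion and no masking, and it sets out from 9. A Stille coupling with methyl 2-(tributylstannyl)acrylate [Pd2(dba)3, P(t-Bu)3, CuI, DMF, 60 °C] tolerates the free ketone. It gives methyl 2-{3,4,6-trimethoxy-2-[(S)-4-(tert-butyldimethylsilyloxy)pentanoyl]phenyl}acrylate F2. Lemieux–Johnson cleavage of the 1,1-disubstituted alkene (OsO4 cat., NaIO4, 2,6-lutidine, dioxane–water) turns C=CH2 into the C1 ketone. This comes back to the route at 15, so step 5, with its O- versus C-alkylation issue, is bypassed as well.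

Step 2. The lactolate may open already at −78 °C, so that the ketone is attacked a second time or is enolised by the aryllithium. The lactone itself may also be deprotonated. The fallback uses an acyl donor that cannot over-react and moves protection ahead of the coupling. It sets out from 4, which is opened with MeNHOMe·HCl/i-PrMgCl (THF, −20 °C) to (S)-4-hydroxy-N-methoxy-N-methylpentanamide F3. This is silylated at once (TBSCl, imidazole, DMF) to (S)-4-(tert-butyldimethylsilyloxy)-N-methoxy-N-methylpentanamide F4. Aryllithium 5, made from 3 as before, is acylated by F4, a ketone synthesis that stops cleanly after one addition. The route is rejoined at 8, and step 3 is no longer needed.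

Further compounds
F1 | step 7 | methyl (5S)-3-(2-bromo-3,5,6-trimethoxybenzoyl)-5-(tert-butyldimethylsilyloxy)-2-oxohexanoate (C3 epimers, enolised) | COC(=O)C(=O)C(C[C@H](C)O[Si](C)(C)C(C)(C)C)C(=O)c1c(Br)c(OC)cc(OC)c1OC
F2 | step 6 | methyl 2-{3,4,6-trimethoxy-2-[(S)-4-(tert-butyldimethylsilyloxy)pentanoyl]phenyl}acrylate | C=C(C(=O)OC)c1c(OC)cc(OC)c(OC)c1C(=O)CC[C@H](C)O[Si](C)(C)C(C)(C)C
F3 | step 2 | (S)-4-hydroxy-N-methoxy-N-methylpentanamide | CON(C)C(=O)CC[C@H](C)O
F4 | step 2 | (S)-4-(tert-butyldimethylsilyloxy)-N-methoxy-N-methylpentanamide | CON(C)C(=O)CC[C@H](C)O[Si](C)(C)C(C)(C)C
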